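The dihydrobenzofuran is cut at O1–C7a and C3–C3a. The feature exploited is that O1 and C3 are bonded to adjacent carbons of ring A (C7a and C3a), the footprint of an aryne, while O1–C2–C3, with ring C on C2 and ring B on C3, is a trans-diaryl epoxide in disguise. Ring A is therefore delivered as an aryne that inserts into one C–O bond of an enantiopure stilbene oxide: a single operation makes both bonds, closes the furan ring and sets C3 trans to the retained C2 centre. The precursors are an ortho-silylaryl triflate carrying chlorine and a methyl ester, and a (2R,3R)-epoxide whose ring C is an electron-poor bis-tosylate.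

Key step: step 7

Assumption: benzofuran numbering is used (O1, C2, C3, C3a, C4–C7, C7a); ring A is the benzo ring, ring B the aryl on C3, ring C the aryl on C2, ring D the aryl of the styryl arm; TMPMgCl·LiCl, the D-fructose-derived Shi ketone and Bu4N[Ph3SiF2] are taken as purchased reagents.

Step 1
Reactants: 1 methyl 2-chloro-4-hydroxybenzoate
Product: 2 methyl 4-[(tert-butoxycarbonyl)oxy]-2-chlorobenzoate
Conditions: Boc2O, DMAP (cat.), CH2Cl2, rt
Reagents that add atoms: di-tert-butyl dicarbonate, CC(C)(C)OC(=O)OC(=O)OC(C)(C)C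
Why: DMAP-catalysed O-acylation of the phenol (carbonate formation) installs a metalation-directing group that a secondary amine can later remove without touching the methyl ester.

Step 2
Reactants: 2 methyl 4-[(tert-butoxycarbonyl)oxy]-2-chlorobenzoate
Product: 4 methyl 4-[(tert-butoxycarbonyl)oxy]-2-chloro-3-(trimethylsilyl)benzoate, via arylmagnesium chloride 3 (not isolated)
Conditions: TMPMgCl·LiCl (1.2 equiv), THF, −20 → 0 °C; then Me3SiOTf (1.5 equiv), −40 °C → rt
Reagents that add atoms: trimethylsilyl trifluoromethanesulfonate, C[Si](C)(C)OS(=O)(=O)C(F)(F)F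
Why: Directed ortho-magnesiation with the hindered magnesium amide should take place at C3, the only C–H flanked by two acidifying and coordinating groups (chlorine and the carbonate), the aryl–magnesium bond tolerates the ester and resists acyl migration at 0 °C, and the strongly electrophilic silyl triflate then silylates the hindered carbon.

Step 3
Reactants: 4 methyl 4-[(tert-butoxycarbonyl)oxy]-2-chloro-3-(trimethylsilyl)benzoate
Product: 6 methyl 2-chloro-4-[(trifluoromethanesulfonyl)oxy]-3-(trimethylsilyl)benzoate, via silyl phenol 5 (not isolated)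
Conditions: Et2NH (1.5 equiv), DBU (1.5 equiv), MeCN, 40 °C; then PhNTf2 (1.5 equiv), rt
Reagents that add atoms: N-phenylbis(trifluoromethanesulfonimide), O=S(=O)(N(c1ccccc1)S(=O)(=O)C(F)(F)F)C(F)(F)F
Why: Aminolysis of the aryl carbonate (acyl transfer to diethylamine) frees the phenol, which is O-sulfonylated in the same flask by the mild triflating agent under amidine base, conditions under which the methyl ester and the C–Si bond should persist.

Step 4
Reactants: 7 3,4-dihydroxybenzaldehyde
Product: 8 3,4-bis(tosyloxy)benzaldehyde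
Conditions: TsCl (2.3 equiv), K2CO3, acetone, reflux
Reagents that add atoms: 4-methylbenzenesulfonyl chloride, Cc1ccc(cc1)S(=O)(=O)Cl
Why: O-Sulfonylation of both phenols makes ring C electron-poor, which later decides which epoxide C–O bond breaks, and gives a protecting group that withstands fluoride, hydride and weak base.

Step 5
Reactants: 8 3,4-bis(tosyloxy)benzaldehyde; 9 diethyl (3,5-dimethoxybenzyl)phosphonate
Product: 10 (E)-3,4-bis(tosyloxy)-3',5'-dimethoxystilbene
Conditions: NaH, THF, 0 °C → rt
Reagents that add atoms: none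
Why: Horner–Wadsworth–Emmons olefination of an aryl aldehyde with a benzylphosphonate anion should give the (E)-stilbene with high selectivity, and the non-nucleophilic conditions leave the aryl sulfonates intact.

Step 6
Reactants: 10 (E)-3,4-bis(tosyloxy)-3',5'-dimethoxystilbene
Product: 11 (2R,3R)-2-[3,4-bis(tosyloxy)phenyl]-3-(3,5-dimethoxyphenyl)oxirane
Conditions: D-fructose-derived Shi ketone (30 mol %), Oxone (2KHSO5·KHSO4·K2SO4), K2CO3, Bu4NHSO4 (cat.), MeCN/CH2(OMe)2, aq. Na2B4O7 buffer, 0 °C
Reagents that add atoms: potassium peroxymonosulfate KHSO5 (the oxidant in Oxone), [K+].[O-]S(=O)(=O)OO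
Why: Shi asymmetric epoxidation, in which the chiral dioxirane approaches the trans-alkene through the spiro transition state on the face that gives (R,R)-epoxides from trans-stilbenes, sets both epoxide centres by catalyst control, and recrystallisation of the epoxide can raise its enantiomeric purity.

Step 7
Reactants: 6 methyl 2-chloro-4-[(trifluoromethanesulfonyl)oxy]-3-(trimethylsilyl)benzoate; 11 (2R,3R)-2-[3,4-bis(tosyloxy)phenyl]-3-(3,5-dimethoxyphenyl)oxirane
Product: 13 methyl (2S,3S)-2-[3,4-bis(tosyloxy)phenyl]-4-chloro-3-(3,5-dimethoxyphenyl)-2,3-dihydro-1-benzofuran-5-carboxylate, via aryne 12 (not isolated)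
Conditions: Bu4N[Ph3SiF2] (2.0 equiv), toluene, 50 °C; 6 (1.8 equiv) added slowly to 11 (1.0 equiv)
Reagents that add atoms: none
Why: Proposed new method: fluoride removes the silyl group and triflate departs to give aryne 12, whose C7a terminus (remote from chlorine, para to the ester) is the wider-angled, more electrophilic carbon, so the epoxide oxygen should add there and the aryl anion develop at C3a beside chlorine, as in distortion-controlled additions to 3-haloarynes. The O-aryl oxiranium/aryl-anion zwitterion then breaks the C3–O bond, because the two sulfonyloxy groups deny ring C any ability to carry positive charge at C2, and the C3a anion captures C3; the closest known reaction type is the insertion of benzyne into the benzylic C–O bond of styrene oxide. The dihydrofuran ring is thus closed by cation–anion collapse between C3a and C3, a stepwise and formally 5-endo closure, since a concerted displacement with the leaving oxygen inside the forming ring is geometrically barred. C2 never loses a bond and keeps the configuration set in step 6, while C3 is re-formed on the face the oxygen has just left (tight ion pair in a non-polar medium) and in any case anti to the C2 aryl group, so the (2R,3R)-epoxide maps onto the trans-(2S,3S) product, the descriptors changing only through CIP priorities. Three selectivities are needed: aryne regiochemistry (secured by the C4 chlorine and the C5 ester), choice of the C–O bond (secured by the electron-poor ring C) and trans closure (secured by the C2 centre). Toluene and an anhydrous, weakly basic fluoride source are chosen so that the aryl anion is not protonated by solvent and the oxiranium is not opened by an external nucleophile.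

Step 8
Reactants: 13 methyl (2S,3S)-2-[3,4-bis(tosyloxy)phenyl]-4-chloro-3-(3,5-dimethoxyphenyl)-2,3-dihydro-1-benzofuran-5-carboxylate
Product: 14 methyl (2S,3S)-2-[3,4-bis(tosyloxy)phenyl]-3-(3,5-dimethoxyphenyl)-2,3-dihydro-1-benzofuran-5-carboxylate
Conditions: Pd(OAc)2 (5 mol %), P(t-Bu)3·HBF4 (10 mol %), HCO2Na (3 equiv), DMF, 80 °C
Reagents that add atoms: none
Why: Palladium-catalysed transfer hydrodehalogenation, in which zerovalent palladium carrying the bulky electron-rich phosphine inserts into the ester-activated C4–Cl bond but not into aryl sulfonate C–O bonds, formate replaces chloride and loses CO2 to give an aryl palladium hydride that eliminates the arene, with no alkene yet present and the stereocentres untouched.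

Step 9
Reactants: 14 methyl (2S,3S)-2-[3,4-bis(tosyloxy)phenyl]-3-(3,5-dimethoxyphenyl)-2,3-dihydro-1-benzofuran-5-carboxylate
Product: 15 [(2S,3S)-2-[3,4-bis(tosyloxy)phenyl]-3-(3,5-dimethoxyphenyl)-2,3-dihydro-1-benzofuran-5-yl]methanol
Conditions: i-Bu2AlH (2.5 equiv), CH2Cl2, −78 → 0 °C; aq. potassium sodium tartrate
Reagents that add atoms: none
Why: Aluminium hydride reduction of the methyl ester, now free of its ortho chlorine, should give the benzylic alcohol at low temperature, where aryl sulfonates and the benzylic aryl ether are inert.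

Step 10
Reactants: 15 [(2S,3S)-2-[3,4-bis(tosyloxy)phenyl]-3-(3,5-dimethoxyphenyl)-2,3-dihydro-1-benzofuran-5-yl]methanol
Product: 16 (2S,3S)-2-[3,4-bis(tosyloxy)phenyl]-3-(3,5-dimethoxyphenyl)-2,3-dihydro-1-benzofuran-5-carbaldehyde
Conditions: Dess–Martin periodinane, CH2Cl2, 0 °C → rt
Reagents that add atoms: none
Why: Dess–Martin oxidation converts the benzylic alcohol into the aldehyde under neutral, non-epimerising conditions without over-oxidation.

Step 11
Reactants: 16 (2S,3S)-2-[3,4-bis(tosyloxy)phenyl]-3-(3,5-dimethoxyphenyl)-2,3-dihydro-1-benzofuran-5-carbaldehyde; 9 diethyl (3,5-dimethoxybenzyl)phosphonate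
Product: 18 4-[(2S,3S)-3-(3,5-dimethoxyphenyl)-5-[(E)-2-(3,5-dimethoxyphenyl)ethenyl]-2,3-dihydro-1-benzofuran-2-yl]benzene-1,2-diol, via bis-tosylate stilbene 17 (not isolated)
Conditions: NaH, THF, 0 °C → rt; then KOH, MeOH/H2O, 55 °C, under argon; aq. HCl work-up
Reagents that add atoms: none
Why: Horner–Wadsworth–Emmons olefination of the aryl aldehyde with the benzylphosphonate anion should give the (E)-styryl arm, and hydroxide added to the same flask then cleaves the two aryl sulfonates at sulfur (saponification), their electron-withdrawing role being over, while neither stereocentre carries a hydrogen acidic enough to epimerise.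

Step 12
Reactants: 18 4-[(2S,3S)-3-(3,5-dimethoxyphenyl)-5-[(E)-2-(3,5-dimethoxyphenyl)ethenyl]-2,3-dihydro-1-benzofuran-2-yl]benzene-1,2-diol
Product: 19 4-[(2S,3S)-3-(3,5-dihydroxyphenyl)-5-[(E)-2-(3,5-dihydroxyphenyl)ethenyl]-2,3-dihydro-1-benzofuran-2-yl]benzene-1,2-diol
Conditions: BBr3 (10 equiv), CH2Cl2, −78 °C → rt; MeOH, then H2O
Reagents that add atoms: none
Why: Lewis acid ether cleavage (BBr3 demethylation by bromide attack on the O-methyl groups of the ether–borane adducts) should free the four remaining phenols, the catechol being tied up at once as a cyclic boron ester that keeps ring C from assisting ionisation of the C2–O1 bond, so the trans-(2S,3S) centres persist.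

Compound list
1 | methyl 2-chloro-4-hydroxybenzoate | COC(=O)c1ccc(O)cc1Cl | starting material
2 | methyl 4-[(tert-butoxycarbonyl)oxy]-2-chlorobenzoate | COC(=O)c1ccc(OC(=O)OC(C)(C)C)cc1Cl | intermediate
3 | [6-[(tert-butoxycarbonyl)oxy]-2-chloro-3-(methoxycarbonyl)phenyl]magnesium chloride (LiCl complex) | COC(=O)c1ccc(OC(=O)OC(C)(C)C)c([Mg]Cl)c1Cl | intermediate (not isolated)
4 | methyl 4-[(tert-butoxycarbonyl)oxy]-2-chloro-3-(trimethylsilyl)benzoate | COC(=O)c1ccc(OC(=O)OC(C)(C)C)c([Si](C)(C)C)c1Cl | intermediate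
5 | methyl 2-chloro-4-hydroxy-3-(trimethylsilyl)benzoate | COC(=O)c1ccc(O)c([Si](C)(C)C)c1Cl | intermediate (not isolated)
6 | methyl 2-chloro-4-[(trifluoromethanesulfonyl)oxy]-3-(trimethylsilyl)benzoate | COC(=O)c1ccc(OS(=O)(=O)C(F)(F)F)c([Si](C)(C)C)c1Cl | intermediate
7 | 3,4-dihydroxybenzaldehyde | O=Cc1ccc(O)c(O)c1 | starting material
8 | 3,4-bis(tosyloxy)benzaldehyde | O=Cc1ccc(OS(=O)(=O)c2ccc(C)cc2)c(OS(=O)(=O)c2ccc(C)cc2)c1 | intermediate
9 | diethyl (3,5-dimethoxybenzyl)phosphonate | CCOP(=O)(Cc1cc(OC)cc(OC)c1)OCC | starting material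
10 | (E)-3,4-bis(tosyloxy)-3',5'-dimethoxystilbene | COc1cc(OC)cc(/C=C/c2ccc(OS(=O)(=O)c3ccc(C)cc3)c(OS(=O)(=O)c3ccc(C)cc3)c2)c1 | intermediate
11 | (2R,3R)-2-[3,4-bis(tosyloxy)phenyl]-3-(3,5-dimethoxyphenyl)oxirane | COc1cc(OC)cc(c1)[C@H]1O[C@@H]1c1ccc(OS(=O)(=O)c2ccc(C)cc2)c(OS(=O)(=O)c2ccc(C)cc2)c1 | intermediate
12 | methyl 2-chloro-3,4-didehydrobenzoate (aryne) | COC(=O)C1=C(Cl)C#CC=C1 | intermediate (not isolated)
13 | methyl (2S,3S)-2-[3,4-bis(tosyloxy)phenyl]-4-chloro-3-(3,5-dimethoxyphenyl)-2,3-dihydro-1-benzofuran-5-carboxylate (trans) | COC(=O)c1ccc2c(c1Cl)[C@H](c1cc(OC)cc(OC)c1)[C@@H](c1ccc(OS(=O)(=O)c3ccc(C)cc3)c(OS(=O)(=O)c3ccc(C)cc3)c1)O2 | intermediate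
14 | methyl (2S,3S)-2-[3,4-bis(tosyloxy)phenyl]-3-(3,5-dimethoxyphenyl)-2,3-dihydro-1-benzofuran-5-carboxylate | COC(=O)c1ccc2c(c1)[C@H](c1cc(OC)cc(OC)c1)[C@@H](c1ccc(OS(=O)(=O)c3ccc(C)cc3)c(OS(=O)(=O)c3ccc(C)cc3)c1)O2 | intermediate
15 | [(2S,3S)-2-[3,4-bis(tosyloxy)phenyl]-3-(3,5-dimethoxyphenyl)-2,3-dihydro-1-benzofuran-5-yl]methanol | OCc1ccc2c(c1)[C@H](c1cc(OC)cc(OC)c1)[C@@H](c1ccc(OS(=O)(=O)c3ccc(C)cc3)c(OS(=O)(=O)c3ccc(C)cc3)c1)O2 | intermediate
16 | (2S,3S)-2-[3,4-bis(tosyloxy)phenyl]-3-(3,5-dimethoxyphenyl)-2,3-dihydro-1-benzofuran-5-carbaldehyde | O=Cc1ccc2c(c1)[C@H](c1cc(OC)cc(OC)c1)[C@@H](c1ccc(OS(=O)(=O)c3ccc(C)cc3)c(OS(=O)(=O)c3ccc(C)cc3)c1)O2 | intermediate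
17 | (2S,3S)-2-[3,4-bis(tosyloxy)phenyl]-3-(3,5-dimethoxyphenyl)-5-[(E)-2-(3,5-dimethoxyphenyl)ethenyl]-2,3-dihydro-1-benzofuran | COc1cc(OC)cc(/C=C/c2ccc3c(c2)[C@H](c2cc(OC)cc(OC)c2)[C@@H](c2ccc(OS(=O)(=O)c4ccc(C)cc4)c(OS(=O)(=O)c4ccc(C)cc4)c2)O3)c1 | intermediate (not isolated)
18 | 4-[(2S,3S)-3-(3,5-dimethoxyphenyl)-5-[(E)-2-(3,5-dimethoxyphenyl)ethenyl]-2,3-dihydro-1-benzofuran-2-yl]benzene-1,2-diol | COc1cc(OC)cc(/C=C/c2ccc3c(c2)[C@H](c2cc(OC)cc(OC)c2)[C@@H](c2ccc(O)c(O)c2)O3)c1 | intermediate
19 | 4-[(2S,3S)-3-(3,5-dihydroxyphenyl)-5-[(E)-2-(3,5-dihydroxyphenyl)ethenyl]-2,3-dihydro-1-benzofuran-2-yl]benzene-1,2-diol (CNP0207985.1) | Oc1cc(O)cc(/C=C/c2ccc3c(c2)[C@H](c2cc(O)cc(O)c2)[C@@H](c2ccc(O)c(O)c2)O3)c1 | target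

Total step count: 12. Longest linear sequence: 9 steps (from 1 through steps 1–3 and 7–12; the branch from 7 through steps 4–6 and 7–12 is equally long).

Steps most likely to fail

Step 7. The epoxide oxygen is a weak nucleophile, so the aryne may be lost to self-reaction before it is captured. Once the zwitterion has formed, the aryl anion may be protonated or may expel the neighbouring chloride before the C3–O bond ionises. The oxiranium may also be opened by an external nucleophile, or a 1,2-shift of hydride or aryl (Meinwald-type) may outrun ring closure. The fallback replaces the insertion by known chemistry, the enantioselective rhodium-carbene C–H insertion route to 2,3-diaryl-dihydrobenzofurans; it sets out from phosphonate 9 together with commercial 5-bromo-2-hydroxybenzaldehyde and comes back to the route at 19. Williamson alkylation of 5-bromo-2-hydroxybenzaldehyde with 3,4-dimethoxybenzyl chloride (K2CO3, DMF) should give 5-bromo-2-[(3,4-dimethoxyphenyl)methoxy]benzaldehyde F1. Addition of 3,5-dimethoxyphenylmagnesium bromide gives the diaryl carbinol F2, which MnO2 oxidises to the diaryl ketone F3. Hydrazine hydrate converts it into hydrazone F4, and MnO2 oxidises that to the diaryl diazomethane F5. Dirhodium tetrakis[(S)-N-phthaloyl-(1-adamantyl)glycinate], Rh2(S-PTAD)4 (or its mirror image, whichever delivers 3S), should then insert the donor/donor carbene into the benzylic C–H bond to give the cis-(2R,3S)-5-bromo-2-(3,4-dimethoxyphenyl)-3-(3,5-dimethoxyphenyl)-2,3-dihydro-1-benzofuran F6. Bromine–lithium exchange (n-BuLi, THF, −78 °C) and DMF give the cis aldehyde F7, and Horner–Wadsworth–Emmons olefination with 9 (KOt-Bu, THF) gives the cis hexamethyl ether F8. BBr3 then removes all six methyl groups while the electron-rich ring C allows reversible ionisation of C2–O1, so that C2 should epimerise to the favoured trans arrangement and 19 results; this is why ring C carries methyl ethers, not sulfonates, in this branch.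

Step 2. Silylation of the doubly flanked aryl–magnesium bond may be slow, and on forcing the silyl triflate may strip the carbonate or the magnesium aryl may undergo acyl migration. The fallback forms the C–Si bond by halogen–lithium exchange and retro-Brook migration instead; it sets out from 2 (through its magnesium derivative 3) and comes back at 5. Quenching 3 with iodine should give methyl 4-[(tert-butoxycarbonyl)oxy]-2-chloro-3-iodobenzoate F9. CF3CO2H in CH2Cl2 removes the carbonate to give methyl 2-chloro-4-hydroxy-3-iodobenzoate F10, and (Me3Si)2NH silylates the phenol to methyl 2-chloro-3-iodo-4-[(trimethylsilyl)oxy]benzoate F11. n-BuLi at −100 °C should effect iodine–lithium exchange faster than addition to the ester, and the aryllithium undergoes 1,3-migration of silicon from oxygen to carbon, giving 5 after protonation. 5 is then triflated as in the second half of step 3.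

Step 12. The Lewis acid and the HBr it sets free may ionise the benzylic C2–O1 bond with the help of the ring C oxygens, or protonate the electron-rich stilbene, so that ring opening and oligomerisation accompany demethylation. The fallback reverses the order of the two deprotections so that ring C stays electron-poor while the Lewis acid is present; it sets out from 16 and comes back at 19. The olefination of step 11 is worked up without KOH and 17 is isolated. BBr3 then cleaves the four methyl ethers to give the tetraphenol bis-tosylate 4-[(2S,3S)-3-(3,5-dihydroxyphenyl)-5-[(E)-2-(3,5-dihydroxyphenyl)ethenyl]-2,3-dihydro-1-benzofuran-2-yl]-1,2-phenylene bis(4-methylbenzenesulfonate) F12. Degassed aqueous-methanolic KOH at 40 °C under argon removes the sulfonates last and gives 19.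

Further compounds
F1 | step 7 | 5-bromo-2-[(3,4-dimethoxyphenyl)methoxy]benzaldehyde | O=Cc1cc(Br)ccc1OCc1ccc(OC)c(OC)c1
F2 | step 7 | [5-bromo-2-[(3,4-dimethoxyphenyl)methoxy]phenyl](3,5-dimethoxyphenyl)methanol (racemic) | COc1cc(OC)cc(c1)C(O)c1cc(Br)ccc1OCc1ccc(OC)c(OC)c1
F3 | step 7 | [5-bromo-2-[(3,4-dimethoxyphenyl)methoxy]phenyl](3,5-dimethoxyphenyl)methanone | COc1cc(OC)cc(c1)C(=O)c1cc(Br)ccc1OCc1ccc(OC)c(OC)c1
F4 | step 7 | [5-bromo-2-[(3,4-dimethoxyphenyl)methoxy]phenyl](3,5-dimethoxyphenyl)methanone hydrazone | COc1cc(OC)cc(c1)C(=NN)c1cc(Br)ccc1OCc1ccc(OC)c(OC)c1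
F5 | step 7 | [5-bromo-2-[(3,4-dimethoxyphenyl)methoxy]phenyl](3,5-dimethoxyphenyl)diazomethane | COc1cc(OC)cc(c1)C(=[N+]=[N-])c1cc(Br)ccc1OCc1ccc(OC)c(OC)c1
F6 | step 7 | (2R,3S)-5-bromo-2-(3,4-dimethoxyphenyl)-3-(3,5-dimethoxyphenyl)-2,3-dihydro-1-benzofuran (cis) | Brc1ccc2c(c1)[C@H](c1cc(OC)cc(OC)c1)[C@H](c1ccc(OC)c(OC)c1)O2
F7 | step 7 | (2R,3S)-2-(3,4-dimethoxyphenyl)-3-(3,5-dimethoxyphenyl)-2,3-dihydro-1-benzofuran-5-carbaldehyde (cis) | O=Cc1ccc2c(c1)[C@H](c1cc(OC)cc(OC)c1)[C@H](c1ccc(OC)c(OC)c1)O2
F8 | step 7 | (2R,3S)-2-(3,4-dimethoxyphenyl)-3-(3,5-dimethoxyphenyl)-5-[(E)-2-(3,5-dimethoxyphenyl)ethenyl]-2,3-dihydro-1-benzofuran (cis) | COc1cc(OC)cc(/C=C/c2ccc3c(c2)[C@H](c2cc(OC)cc(OC)c2)[C@H](c2ccc(OC)c(OC)c2)O3)c1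
F9 | step 2 | methyl 4-[(tert-butoxycarbonyl)oxy]-2-chloro-3-iodobenzoate | COC(=O)c1ccc(OC(=O)OC(C)(C)C)c(I)c1Cl
F10 | step 2 | methyl 2-chloro-4-hydroxy-3-iodobenzoate | COC(=O)c1ccc(O)c(I)c1Cl
F11 | step 2 | methyl 2-chloro-3-iodo-4-[(trimethylsilyl)oxy]benzoate | COC(=O)c1ccc(O[Si](C)(C)C)c(I)c1Cl
F12 | step 12 | 4-[(2S,3S)-3-(3,5-dihydroxyphenyl)-5-[(E)-2-(3,5-dihydroxyphenyl)ethenyl]-2,3-dihydro-1-benzofuran-2-yl]-1,2-phenylene bis(4-methylbenzenesulfonate) | Oc1cc(O)cc(/C=C/c2ccc3c(c2)[C@H](c2cc(O)cc(O)c2)[C@@H](c2ccc(OS(=O)(=O)c4ccc(C)cc4)c(OS(=O)(=O)c4ccc(C)cc4)c2)O3)c1
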